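**Assumption:** planaic acid has no stereocentre and no stereogenic double bond, so it is achiral and no stereocontrol is needed.

## Retrosynthetic overview

1. Planaic acid ⇒ depside aldehyde (final CHO → CO2H oxidation) ⇒ its 2-hydroxy precursor (O-methylation) ⇒ ester C–O disconnection into 2,4-dimethoxy-6-pentylbenzoic acid and 2,4-dihydroxy-6-pentylbenzaldehyde.
2. Both halves come from one aldehyde, 2,4-dimethoxy-6-pentylbenzaldehyde: oxidise it for the acyl half, demethylate it for the phenol half.
3. That aldehyde comes from Vilsmeier formylation of 1,3-dimethoxy-5-pentylbenzene.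
4. Key C–C disconnection: the aryl–pentyl bond. The aryl C–Br carbon and C1 of pentanal are both electrophiles; pentanal is used with reversed polarity as its N–H hydrazone (a traceless pentyl carbanion equivalent, N2 lost) under nickel catalysis. One such coupling supplies the side chain of both rings.
5. No ring is formed: both benzene rings are bought as 1-bromo-3,5-dimethoxybenzene.

## Route

Step 1
Reactants: 1 1-bromo-3,5-dimethoxybenzene; 2 pentanal
Product: 4 1,3-dimethoxy-5-pentylbenzene, via pentanal hydrazone 3 (not isolated)
Conditions: 2 (1.8 equiv), N2H4·H2O (2.0 equiv), THF, rt, 1 h; then 1 (1.0 equiv), Ni(cod)2 (cod = 1,5-cyclooctadiene, 10 mol %), PMe3 (20 mol %), K3PO4 (2 equiv), THF, 60 °C, 24 h, argon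
Reagents that add atoms: none
Why: Nickel-catalysed cross-coupling of an N–H hydrazone with an aryl halide (carbonyl umpolung of the Wolff–Kishner type): oxidative addition of 1 to zerovalent nickel, binding and deprotonation of 3, C–C bond formation at the former carbonyl carbon and base-induced loss of N2 from the resulting diazene let C1 of pentanal, natively an electrophile, act as a pentyl carbanion toward the electrophilic aryl carbon in one operation; no stereocentre is formed.

Step 2
Reactants: 4 1,3-dimethoxy-5-pentylbenzene
Product: 6 2,4-dimethoxy-6-pentylbenzaldehyde, via aryl iminium chloride 5 (not isolated)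
Conditions: POCl3 (1.5 equiv), DMF, 0 °C to 80 °C, 3 h; then ice-water, rt
Reagents that add atoms: N,N-dimethylformamide, CN(C)C=O; water, O
Why: Vilsmeier–Haack formylation: the chloroiminium electrophile attacks the position para to one methoxy group and ortho to the other (C4, equivalent to C6) in preference to the doubly flanked C2, and water hydrolyses iminium salt 5 to the aldehyde; no stereocentre.

Step 3
Reactants: 6 2,4-dimethoxy-6-pentylbenzaldehyde (about half of the batch)
Product: 7 2,4-dimethoxy-6-pentylbenzoic acid
Conditions: NaClO2 (3 equiv), NaH2PO4 (3 equiv), 2-methyl-2-butene (10 equiv), t-BuOH/THF/H2O, 0 °C to rt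
Reagents that add atoms: sodium chlorite, [Na+].[O-]Cl=O
Why: Pinnick (Lindgren) oxidation: chlorous acid converts the hindered aryl aldehyde to the acid without touching the ethers, and 2-methyl-2-butene scavenges HOCl so the electron-rich ring is not chlorinated; no stereocentre.

Step 4
Reactants: 6 2,4-dimethoxy-6-pentylbenzaldehyde (other half of the batch)
Product: 9 2,4-dihydroxy-6-pentylbenzaldehyde, via bis(dibromoboryl) ether 8 (not isolated)
Conditions: BBr3 (4 equiv), CH2Cl2, −78 °C to rt, 12 h; then H2O, 0 °C
Reagents that add atoms: none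
Why: Lewis acid ether cleavage: BBr3 coordinates each methoxy oxygen and bromide removes the methyl group by SN2 to give aryl borate 8, which water hydrolyses to the resorcinol aldehyde, the formyl group being only reversibly complexed; no stereocentre.

Step 5
Reactants: 7 2,4-dimethoxy-6-pentylbenzoic acid; 9 2,4-dihydroxy-6-pentylbenzaldehyde
Product: 11 4-formyl-3-hydroxy-5-pentylphenyl 2,4-dimethoxy-6-pentylbenzoate, via mixed trifluoroacetic anhydride 10 (not isolated)
Conditions: 7 (1.05 equiv), 9 (1.0 equiv), (CF3CO)2O (3 equiv), toluene, rt, 3 h; aq. NaHCO3 work-up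
Reagents that add atoms: none
Why: Depside esterification through a mixed trifluoroacetic anhydride: the electron-rich, di-ortho-substituted acid forms the acylium-like anhydride 10, which acylates the free 4-OH of 9 while the 2-OH, hydrogen-bonded to the formyl group and more hindered, stays untouched; no stereocentre.

Step 6
Reactants: 11 4-formyl-3-hydroxy-5-pentylphenyl 2,4-dimethoxy-6-pentylbenzoate
Product: 12 4-formyl-3-methoxy-5-pentylphenyl 2,4-dimethoxy-6-pentylbenzoate
Conditions: MeI (5 equiv), K2CO3 (3 equiv), acetone, reflux, 8 h
Reagents that add atoms: iodomethane, CI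
Why: Williamson O-methylation: K2CO3 deprotonates the chelated phenol and MeI methylates it, while the depside carbonyl, shielded by its ortho methoxy and pentyl groups, resists transesterification and hydrolysis; no stereocentre.

Step 7
Reactants: 12 4-formyl-3-methoxy-5-pentylphenyl 2,4-dimethoxy-6-pentylbenzoate
Product: 13 planaic acid, 4-[(2,4-dimethoxy-6-pentylbenzoyl)oxy]-2-methoxy-6-pentylbenzoic acid
Conditions: NaClO2 (3 equiv), NaH2PO4 (3 equiv), 2-methyl-2-butene (10 equiv), t-BuOH/THF/H2O, rt
Reagents that add atoms: sodium chlorite, [Na+].[O-]Cl=O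
Why: Pinnick (Lindgren) oxidation at pH 3–4 converts the aryl aldehyde to the carboxylic acid under conditions that leave the base-labile depside ester intact, with HOCl scavenged to protect both electron-rich rings; no stereocentre.

## Compound list

1 | 1-bromo-3,5-dimethoxybenzene | COc1cc(Br)cc(OC)c1 | starting material
2 | pentanal | CCCCC=O | starting material
3 | pentanal hydrazone, (E)-pentylidenehydrazine | CCCC/C=N/N | intermediate (not isolated)
4 | 1,3-dimethoxy-5-pentylbenzene | CCCCCc1cc(OC)cc(OC)c1 | intermediate
5 | N-[(2,4-dimethoxy-6-pentylphenyl)methylidene]-N-methylmethanaminium chloride | CCCCCc1cc(OC)cc(OC)c1C=[N+](C)C.[Cl-] | intermediate (not isolated)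
6 | 2,4-dimethoxy-6-pentylbenzaldehyde | CCCCCc1cc(OC)cc(OC)c1C=O | intermediate
7 | 2,4-dimethoxy-6-pentylbenzoic acid | CCCCCc1cc(OC)cc(OC)c1C(=O)O | intermediate
8 | 2,4-bis[(dibromoboranyl)oxy]-6-pentylbenzaldehyde | CCCCCc1cc(OB(Br)Br)cc(OB(Br)Br)c1C=O | intermediate (not isolated)
9 | 2,4-dihydroxy-6-pentylbenzaldehyde | CCCCCc1cc(O)cc(O)c1C=O | intermediate
10 | 2,4-dimethoxy-6-pentylbenzoic trifluoroacetic anhydride | CCCCCc1cc(OC)cc(OC)c1C(=O)OC(=O)C(F)(F)F | intermediate (not isolated)
11 | 4-formyl-3-hydroxy-5-pentylphenyl 2,4-dimethoxy-6-pentylbenzoate | CCCCCc1cc(OC(=O)c2c(CCCCC)cc(OC)cc2OC)cc(O)c1C=O | intermediate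
12 | 4-formyl-3-methoxy-5-pentylphenyl 2,4-dimethoxy-6-pentylbenzoate | CCCCCc1cc(OC(=O)c2c(CCCCC)cc(OC)cc2OC)cc(OC)c1C=O | intermediate
13 | planaic acid, 4-[(2,4-dimethoxy-6-pentylbenzoyl)oxy]-2-methoxy-6-pentylbenzoic acid | CCCCCc1cc(OC(=O)c2c(CCCCC)cc(OC)cc2OC)cc(OC)c1C(=O)O | target

## Step count and risks

Total step count: 7. Longest linear sequence: 6 (steps 1, 2, 4, 5, 6, 7; the branch through step 3 is equally long).

**Most likely to fail: step 1.** Aliphatic N–H hydrazones are the less well-behaved partners in the nickel coupling; azine formation, plain Wolff–Kishner reduction of 3 or N-arylation may win. The fallback sets out from 2 and comes back at 4 by a metal-free reductive coupling. Condense 2 with tosylhydrazide (MeOH, rt) to pentanal N-tosylhydrazone F1. Heat F1 with commercial 3,5-dimethoxyphenylboronic acid and K2CO3 in dioxane at 110 °C. Bamford–Stevens fragmentation gives 1-diazopentane F2 (not isolated), which inserts into the C–B bond to give racemic [1-(3,5-dimethoxyphenyl)pentyl]boronic acid F3 (not isolated). Protodeboronation in the same pot gives 4.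

**Second: step 5.** The hindered acid may react slowly, and the resorcinol aldehyde 9 may be acylated at the wrong oxygen or on carbon. The fallback sets out from 4 (and uses 7) and comes back at 12, so step 6 is no longer needed. NaSEt in DMF at 140 °C removes one methyl group of 4 to give 3-methoxy-5-pentylphenol F6. Vilsmeier–Haack formylation (POCl3, DMF; then water) is expected to go mainly para to the free hydroxyl, through N-[(4-hydroxy-2-methoxy-6-pentylphenyl)methylidene]-N-methylmethanaminium chloride F7 (not isolated), to give 4-hydroxy-2-methoxy-6-pentylbenzaldehyde F8; any ortho-formylated isomer is removed by chromatography. F8 has a single hydroxyl and is acylated with 7 under the trifluoroacetic anhydride conditions (through 10) to give 12 directly.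

**Third: step 4.** BBr3 may degrade or irreversibly complex the aldehyde. The fallback sets out from 4 and comes back at 9 by demethylating before formylating. Molten pyridinium chloride (200 °C) cleaves both ethers of 4 to give 5-pentylbenzene-1,3-diol F4 (olivetol). Vilsmeier–Haack formylation of F4 (POCl3, DMF, 0 °C to rt; then water) proceeds through N-[(2,4-dihydroxy-6-pentylphenyl)methylidene]-N-methylmethanaminium chloride F5 (not isolated) and gives 9; C4 and C6 of F4 are equivalent by symmetry.

Further compounds
F1 | step 1 | pentanal N-tosylhydrazone | CCCC/C=N/NS(=O)(=O)c1ccc(C)cc1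
F2 | step 1 | 1-diazopentane | CCCCC=[N+]=[N-]
F3 | step 1 | [1-(3,5-dimethoxyphenyl)pentyl]boronic acid (racemic) | CCCCC(B(O)O)c1cc(OC)cc(OC)c1
F4 | step 4 | 5-pentylbenzene-1,3-diol (olivetol) | CCCCCc1cc(O)cc(O)c1
F5 | step 4 | N-[(2,4-dihydroxy-6-pentylphenyl)methylidene]-N-methylmethanaminium chloride | CCCCCc1cc(O)cc(O)c1C=[N+](C)C.[Cl-]
F6 | step 5 | 3-methoxy-5-pentylphenol | CCCCCc1cc(O)cc(OC)c1
F7 | step 5 | N-[(4-hydroxy-2-methoxy-6-pentylphenyl)methylidene]-N-methylmethanaminium chloride | CCCCCc1cc(O)cc(OC)c1C=[N+](C)C.[Cl-]
F8 | step 5 | 4-hydroxy-2-methoxy-6-pentylbenzaldehyde | CCCCCc1cc(O)cc(OC)c1C=O
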